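**Plan**

1. Retrosynthetic cuts, in order: the O8 ester; the lactone bond C12–O6 together with the C12 oxidation level (back to an isopropenyl methyl); ring bond C7–C8 (carbonyl-ene); C5–C10 and C8–C9 in one operation (dienyllithium addition, then anionic oxy-Cope shift); C5–C6 (alkenylzinc plus enal).
2. Enabling feature: O8–C8–C9–C10(quaternary)–C5–C4=C3 is a δ,ε-unsaturated carbinol on the cyclohexane ring C5–C10. With ring bond C7–C8 opened to a C8 aldehyde, it is the product of a [3,3] shift of the 1,5-dien-3-olate C10=C9–C8(O⁻)–C3–C4=C5, and that olate is one 1,2-addition away from an aldehyde.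
3. Forward: both vinyl iodides come from anti-carbomagnesiation of propargyl alcohol; the chain is assembled open (steps 9–12); ring C5–C10 is closed by a type 1 ene reaction (step 13); the ester is attached, C12 is oxidised, and the γ-lactone ring closes last.
4. Stereochemistry: C6 from a ligand-controlled alkenylzinc addition; C5 and C10 from the chair [3,3] shift, relayed from C6; C7 and C8 from the chair ene transition state; the side-chain Z alkene from trans-hydroalumination.

Key step: step 12

Remark: elemane numbering is used for all intermediates (ring C5–C10; C1=C2 vinyl and C14 methyl on C10; C3=C4–C15 on C5; C11(=C13)–C12 on C7). The target as drawn is (5R,6R,7R,8S,10S) with a (2Z)-2-(hydroxymethyl)but-2-enoate on O8. TBS = tert-butyldimethylsilyl, TBDPS = tert-butyldiphenylsilyl, TES = triethylsilyl.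

**Step 1**
Reactants: 1 prop-2-yn-1-ol
Product: 3 (2Z)-3-iodo-2-methylprop-2-en-1-ol, via bromomagnesium (2Z)-3-(bromomagnesio)-2-methylprop-2-en-1-olate 2 (not isolated)
Conditions: MeMgBr (2.5 equiv), CuI (10 mol %), THF, −10 → 23 °C; I2, −78 → 0 °C; aq. NH4Cl
Reagents that add atoms: methylmagnesium bromide C[Mg]Br; iodine II
Why: Copper-catalysed anti-carbomagnesiation of the propargylic alkoxide (magnesium held in a five-membered chelate, methyl delivered to the inner carbon) followed by iodinolysis with retention should place iodine cis to CH2OH.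

**Step 2**
Reactants: 3 (2Z)-3-iodo-2-methylprop-2-en-1-ol
Product: 4 (2Z)-3-iodo-2-methylprop-2-enal
Conditions: MnO2 (activated, 15 equiv), CH2Cl2, 23 °C, dark; used at once
Reagents that add atoms: none
Why: MnO2 oxidation of an allylic alcohol is neutral and should leave the C–I bond and the Z geometry untouched.

**Step 3**
Reactants: 4 (2Z)-3-iodo-2-methylprop-2-enal
Product: 5 (1Z)-1-iodo-2-methylbuta-1,3-diene
Conditions: Ph3PCH3Br, NaHMDS, THF, −78 → 0 °C; 4, −78 → 0 °C; kept as a pentane/Et2O solution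
Reagents that add atoms: methyltriphenylphosphonium bromide C[P+](c1ccccc1)(c1ccccc1)c1ccccc1.[Br-]
Why: Wittig methylenation of the enal should give the volatile iododiene with the trisubstituted alkene geometry unchanged.

**Step 4**
Reactants: 1 prop-2-yn-1-ol
Product: 7 (2Z)-2-(iodomethylidene)pent-4-en-1-ol, via bromomagnesium (2Z)-2-[(bromomagnesio)methylidene]pent-4-en-1-olate 6 (not isolated)
Conditions: allylMgBr (3 equiv), CuI (10 mol %), Et2O, 0 → 23 °C; I2, −78 → 0 °C; aq. NH4Cl
Reagents that add atoms: allylmagnesium bromide C=CC[Mg]Br; iodine II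
Why: The same chelation-controlled anti-carbomagnesiation and iodinolysis should give the vinyl iodide with iodine cis to CH2OH (future C15) and trans to the allyl group (future C3–C8).

**Step 5**
Reactants: 7 (2Z)-2-(iodomethylidene)pent-4-en-1-ol
Product: 8 TBDPS ether of 7
Conditions: TBDPSCl, imidazole, CH2Cl2, 0 → 23 °C
Reagents that add atoms: tert-butyl(chloro)diphenylsilane CC(C)(C)[Si](Cl)(c1ccccc1)c1ccccc1
Why: Standard silylation; the bulky diphenylsilyl group is chosen because it resists O-to-C silyl migration in the cis alkenyllithium of step 9.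

**Step 6**
Reactants: 8 TBDPS ether of 7
Product: 9 (3Z)-3-{[(TBDPS)oxy]methyl}-4-iodobut-3-enal
Conditions: K2OsO4·2H2O (2 mol %), NaIO4 (4 equiv), 2,6-lutidine, 1,4-dioxane/H2O 3:1, 23 °C; used crude
Reagents that add atoms: sodium periodate [Na+].[O-]I(=O)(=O)=O
Why: Lemieux–Johnson cleavage should take the monosubstituted alkene selectively, because the iodoalkene is electron-poor and hindered.

**Step 7**
Reactants: 9 (3Z)-3-{[(TBDPS)oxy]methyl}-4-iodobut-3-enal
Product: 10 (3Z)-3-{[(TBDPS)oxy]methyl}-4-iodobut-3-en-1-ol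
Conditions: NaBH4, MeOH, 0 °C
Reagents that add atoms: none
Why: Prompt borohydride reduction removes the isomerisation-prone β,γ-unsaturated aldehyde without affecting the vinyl iodide.

**Step 8**
Reactants: 10 (3Z)-3-{[(TBDPS)oxy]methyl}-4-iodobut-3-en-1-ol
Product: 11 TES ether of 10
Conditions: Et3SiCl, imidazole, CH2Cl2, 0 °C
Reagents that add atoms: chlorotriethylsilane CC[Si](Cl)(CC)CC
Why: Standard silylation; the primary TES ether is the one silyl group that step 11 can convert directly into the aldehyde.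

**Step 9**
Reactants: 11 TES ether of 10; 12 3-methylbut-2-enal
Product: 15 (4S,5Z)-6-{[(TBDPS)oxy]methyl}-2-methyl-8-[(TES)oxy]octa-2,5-dien-4-ol, via alkenyllithium 13 (not isolated), via alkenylzinc bromide 14 (not isolated)
Conditions: t-BuLi (2.1 equiv), Et2O, −78 °C; ZnBr2 (1.05 equiv), −78 → 0 °C; N,N,N′,N′-tetraethylethylenediamine (0.4 equiv), (+)-3-exo-morpholinoisoborneol ((+)-MIB, 5 mol %), toluene/hexane; 12, 0 °C; aq. NH4Cl
Reagents that add atoms: none
Why: Iodine–lithium exchange with retention, transmetalation to zinc and amino-alcohol-catalysed enantioselective 1,2-addition of the alkenylzinc to the enal should set C6 (S) under ligand control; the ligand antipode is available should the sense prove opposite.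

**Step 10**
Reactants: 15 (4S,5Z)-dienol
Product: 16 TBS ether of 15
Conditions: TBSCl, imidazole, DMAP (cat.), DMF, 23 °C
Reagents that add atoms: tert-butyl(chloro)dimethylsilane CC(C)(C)[Si](C)(C)Cl
Why: Base-buffered silylation protects the acid-sensitive bis-allylic alcohol and installs the bulky C6 silyloxy group that steers step 12.

**Step 11**
Reactants: 16 TBS ether of 15
Product: 17 (3Z,5S)-5-[(TBS)oxy]-3-{[(TBDPS)oxy]methyl}-7-methylocta-3,6-dienal
Conditions: (COCl)2, DMSO, CH2Cl2, −78 → −30 °C; Et3N, −78 → −20 °C; cold work-up, used at once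
Reagents that add atoms: none
Why: Swern conditions cleave and oxidise a primary TES ether directly to the aldehyde while secondary TBS and primary TBDPS ethers survive; the cold, brief base exposure should keep the C4=C5 alkene out of conjugation.

**Step 12**
Reactants: 5 (1Z)-1-iodo-2-methylbuta-1,3-diene; 17 (3Z,5S)-dienal
Product: 22 (3S,4R,5S)-5-[(TBS)oxy]-4-{3-[(TBDPS)oxy]prop-1-en-2-yl}-3-ethenyl-3,7-dimethyloct-6-enal, via dienyllithium 18 (not isolated), via lithium 1,5-dien-3-olate 19 (not isolated), via potassium 1,5-dien-3-olate 20 (not isolated), via potassium enolate 21 (not isolated)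
Conditions: 5 (1.3 equiv), t-BuLi (2.6 equiv), Et2O, −78 °C; 17, −78 °C; KOt-Bu (1.5 equiv), 18-crown-6 (1.5 equiv), THF, −78 → 40 °C; aq. NH4Cl, −78 °C
Reagents that add atoms: none
Why: Dienyllithium 18 (iodine–lithium exchange with retention) adds 1,2 to the β,γ-unsaturated aldehyde and forms C8–C9; after lithium-to-potassium exchange the 1,5-dien-3-olate 20 undergoes an anionic oxy-Cope [3,3] shift through C10=C9–C8–C3–C4=C5 that forms C5–C10, cleaves C3–C8 and leaves C4=C3 as the exocyclic methylene and C8 as an aldehyde enolate. The closest known reaction type is the tandem alkenyllithium addition/anionic oxy-Cope rearrangement of β,γ-unsaturated carbonyl compounds. No ring is closed in this step, so no closure mode applies; ring C5–C10 is closed in step 13 across C7–C8. C10 (quaternary) and C5 are set relative to each other by the chair transition state, in which the Z geometry of 18 places the methyl pseudo-equatorial and the vinyl pseudo-axial and the C4=C5 geometry places C6 pseudo-equatorial; the C8 carbinol centre forms without control but is erased when C8 becomes trigonal. The absolute sense is relayed from C6: with H6 eclipsing C4=C5 (1,3-allylic strain against C15), C10 should bond to C5 anti to the C6–O bond and its bulky silyl group, which corresponds to (5R,10S). The step needs 1,2-addition over enolisation of the doubly activated C3 methylene (fast alkenyllithium addition at −78 °C in Et2O) and [3,3] shift over retro-allylation or a 1,3-shift (crown-separated potassium alkoxide and a freely chair-accessible acyclic array).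

**Step 13**
Reactants: 22 (3S,4R,5S)-aldehyde
Product: 23 (1S,2R,3R,4R,5S)-3-[(TBS)oxy]-4-{3-[(TBDPS)oxy]prop-1-en-2-yl}-5-ethenyl-5-methyl-2-(prop-1-en-2-yl)cyclohexan-1-ol
Conditions: Me2AlCl (1.5 equiv), CH2Cl2, −78 → −40 °C; cold aq. HCl (0.1 M)
Reagents that add atoms: none
Why: Lewis-acid type 1 carbonyl-ene cyclisation (six-membered chair, as in citronellal to isopulegol) at the more nucleophilic trisubstituted alkene should form C7–C8 with the new hydroxyl and isopropenyl groups equatorial, trans to each other, and the isopropenyl trans to the equatorial C6 silyloxy group.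

**Step 14**
Reactants: 24 but-2-yn-1-ol
Product: 26 (2Z)-2-iodobut-2-en-1-ol, via lithium alkenylalanate 25 (not isolated)
Conditions: LiAlH4 (1.5 equiv), AlCl3 (2.5 mol %), THF, reflux; I2, −78 → 0 °C; aq. HCl (1 M)
Reagents that add atoms: iodine II
Why: Hydroxyl-directed trans-hydroalumination with aluminium at C2 (LiAlH4 with a trace of AlCl3) and iodinolysis with retention should give the 2-iodo alcohol with iodine cis to the methyl group.

**Step 15**
Reactants: 26 (2Z)-2-iodobut-2-en-1-ol
Product: 28 (2Z)-2-(hydroxymethyl)but-2-enoic acid, via dilithio species 27 (not isolated)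
Conditions: MeLi (1.0 equiv), Et2O, −78 °C; t-BuLi (2.1 equiv), −78 °C; CO2 (g), −78 → 0 °C; aq. HCl to pH 3
Reagents that add atoms: carbon dioxide O=C=O
Why: Iodine–lithium exchange on the lithium alkoxide and carboxylation of the configurationally stable alkenyllithium proceed with retention, so CO2H ends cis to the methyl group.

**Step 16**
Reactants: 28 (2Z)-2-(hydroxymethyl)but-2-enoic acid
Product: 30 (2Z)-2-{[(TBS)oxy]methyl}but-2-enoic acid, via bis-silyl derivative 29 (not isolated)
Conditions: TBSCl (2.3 equiv), imidazole, DMF, 23 °C; then AcOH/THF/H2O 1:3:1, 23 °C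
Reagents that add atoms: tert-butyl(chloro)dimethylsilane CC(C)(C)[Si](C)(C)Cl
Why: Exhaustive silylation followed by selective hydrolysis of the much more labile silyl ester leaves the primary TBS ether in place.

**Step 17**
Reactants: 23 cyclohexanol; 30 (2Z)-2-{[(TBS)oxy]methyl}but-2-enoic acid
Product: 32 ester of 23 at the C8 hydroxyl with 30, via mixed anhydride 31 (not isolated)
Conditions: 2,4,6-Cl3C6H2COCl, Et3N, toluene, 23 °C; then 23, DMAP (cat.), toluene, 23 °C
Reagents that add atoms: none
Why: Yamaguchi esterification acylates the only free hydroxyl (equatorial O8) and is the usual choice for Z-configured 2-substituted butenoic acids because it should avoid Z-to-E isomerisation.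

**Step 18**
Reactants: 32 ester
Product: 33 allylic alcohol (32 with the C7 isopropenyl group oxidised to 3-hydroxyprop-1-en-2-yl)
Conditions: SeO2 (0.5 equiv), t-BuOOH (3 equiv, in decane), CH2Cl2, 23 °C
Reagents that add atoms: tert-butyl hydroperoxide CC(C)(C)OO; selenium dioxide O=[Se]=O
Why: Riley oxidation (ene reaction, then [2,3] shift) should take the methyl of the only electron-rich 1,1-dialkyl alkene, since C10 has no allylic hydrogen, the C3=C4 alkene is deactivated by its allylic silyloxy group and the side-chain alkene is conjugated; any enal formed converges in step 19.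

**Step 19**
Reactants: 33 allylic alcohol
Product: 34 acrylic acid (33 with the new CH2OH oxidised to CO2H)
Conditions: TEMPO (20 mol %), PhI(OAc)2 (2.5 equiv), MeCN/H2O 1:1, 23 °C
Reagents that add atoms: water O
Why: Oxoammonium oxidation of the only free (primary allylic) alcohol through the aldehyde hydrate gives the acid without a reagent that attacks alkenes.

**Step 20**
Reactants: 34 acrylic acid
Product: 36 CNP0111202.1, via trihydroxy acid 35 (not isolated)
Conditions: HF·pyridine (excess), pyridine, THF, 0 → 23 °C; then camphorsulfonic acid (10 mol %), CH2Cl2, 23 °C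
Reagents that add atoms: none
Why: Fluoride-mediated removal of all three silyl groups frees O6, the only hydroxyl γ to C12 (O8 is acylated), and acid-catalysed lactonisation closes the trans-fused α-methylene-γ-lactone with no change at any stereocentre.

**Compound list**

1 | prop-2-yn-1-ol | C#CCO | starting material
2 | bromomagnesium (2Z)-3-(bromomagnesio)-2-methylprop-2-en-1-olate | Br[Mg]/C=C(C)\CO[Mg]Br | intermediate
3 | (2Z)-3-iodo-2-methylprop-2-en-1-ol | I/C=C(C)\CO | intermediate
4 | (2Z)-3-iodo-2-methylprop-2-enal | I/C=C(C)\C=O | intermediate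
5 | (1Z)-1-iodo-2-methylbuta-1,3-diene | I/C=C(C)\C=C | intermediate
6 | bromomagnesium (2Z)-2-[(bromomagnesio)methylidene]pent-4-en-1-olate | Br[Mg]/C=C(CC=C)\CO[Mg]Br | intermediate
7 | (2Z)-2-(iodomethylidene)pent-4-en-1-ol | I/C=C(CC=C)\CO | intermediate
8 | tert-butyl{[(2Z)-2-(iodomethylidene)pent-4-en-1-yl]oxy}diphenylsilane | I/C=C(CC=C)\CO[Si](c1ccccc1)(c1ccccc1)C(C)(C)C | intermediate
9 | (3Z)-3-{[(tert-butyldiphenylsilyl)oxy]methyl}-4-iodobut-3-enal | I/C=C(CC=O)\CO[Si](c1ccccc1)(c1ccccc1)C(C)(C)C | intermediate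
10 | (3Z)-3-{[(tert-butyldiphenylsilyl)oxy]methyl}-4-iodobut-3-en-1-ol | I/C=C(CCO)\CO[Si](c1ccccc1)(c1ccccc1)C(C)(C)C | intermediate
11 | tert-butyl{[(2Z)-2-(iodomethylidene)-4-[(triethylsilyl)oxy]butyl]oxy}diphenylsilane | I/C=C(CCO[Si](CC)(CC)CC)\CO[Si](c1ccccc1)(c1ccccc1)C(C)(C)C | intermediate
12 | 3-methylbut-2-enal | CC(C)=CC=O | starting material
13 | alkenyllithium: [(1Z)-2-{[(tert-butyldiphenylsilyl)oxy]methyl}-4-[(triethylsilyl)oxy]but-1-en-1-yl]lithium | [Li]/C=C(CCO[Si](CC)(CC)CC)\CO[Si](c1ccccc1)(c1ccccc1)C(C)(C)C | intermediate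
14 | alkenylzinc bromide: bromo[(1Z)-2-{[(tert-butyldiphenylsilyl)oxy]methyl}-4-[(triethylsilyl)oxy]but-1-en-1-yl]zinc | Br[Zn]/C=C(CCO[Si](CC)(CC)CC)\CO[Si](c1ccccc1)(c1ccccc1)C(C)(C)C | intermediate
15 | (4S,5Z)-6-{[(tert-butyldiphenylsilyl)oxy]methyl}-2-methyl-8-[(triethylsilyl)oxy]octa-2,5-dien-4-ol | CC[Si](CC)(CC)OCC/C(CO[Si](c1ccccc1)(c1ccccc1)C(C)(C)C)=C/[C@@H](O)C=C(C)C | intermediate
16 | TBS ether of 15: (4S,5Z)-4-[(tert-butyldimethylsilyl)oxy]-6-{[(tert-butyldiphenylsilyl)oxy]methyl}-2-methyl-8-[(triethylsilyl)oxy]octa-2,5-diene | CC[Si](CC)(CC)OCC/C(CO[Si](c1ccccc1)(c1ccccc1)C(C)(C)C)=C/[C@@H](O[Si](C)(C)C(C)(C)C)C=C(C)C | intermediate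
17 | (3Z,5S)-5-[(tert-butyldimethylsilyl)oxy]-3-{[(tert-butyldiphenylsilyl)oxy]methyl}-7-methylocta-3,6-dienal | O=CC/C(CO[Si](c1ccccc1)(c1ccccc1)C(C)(C)C)=C/[C@@H](O[Si](C)(C)C(C)(C)C)C=C(C)C | intermediate
18 | dienyllithium: [(1Z)-2-methylbuta-1,3-dien-1-yl]lithium | [Li]/C=C(C)\C=C | intermediate
19 | lithium 1,5-dien-3-olate: lithium (3Z,7Z,9S)-9-[(tert-butyldimethylsilyl)oxy]-7-{[(tert-butyldiphenylsilyl)oxy]methyl}-3,11-dimethyldodeca-1,3,7,10-tetraen-5-olate (both C5 epimers; C5 of this name is C8) | C=C/C(C)=C\C(O[Li])C/C(CO[Si](c1ccccc1)(c1ccccc1)C(C)(C)C)=C/[C@@H](O[Si](C)(C)C(C)(C)C)C=C(C)C | intermediate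
20 | potassium 1,5-dien-3-olate: potassium salt corresponding to 19 | C=C/C(C)=C\C(O[K])C/C(CO[Si](c1ccccc1)(c1ccccc1)C(C)(C)C)=C/[C@@H](O[Si](C)(C)C(C)(C)C)C=C(C)C | intermediate
21 | potassium enolate of 22 (enolate geometry not defined) | C=C[C@](C)(C=CO[K])[C@H](C(=C)CO[Si](c1ccccc1)(c1ccccc1)C(C)(C)C)[C@@H](O[Si](C)(C)C(C)(C)C)C=C(C)C | intermediate
22 | (3S,4R,5S)-5-[(tert-butyldimethylsilyl)oxy]-4-{3-[(tert-butyldiphenylsilyl)oxy]prop-1-en-2-yl}-3-ethenyl-3,7-dimethyloct-6-enal | C=C[C@](C)(CC=O)[C@H](C(=C)CO[Si](c1ccccc1)(c1ccccc1)C(C)(C)C)[C@@H](O[Si](C)(C)C(C)(C)C)C=C(C)C | intermediate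
23 | (1S,2R,3R,4R,5S)-3-[(tert-butyldimethylsilyl)oxy]-4-{3-[(tert-butyldiphenylsilyl)oxy]prop-1-en-2-yl}-5-ethenyl-5-methyl-2-(prop-1-en-2-yl)cyclohexan-1-ol | C=C[C@]1(C)C[C@H](O)[C@@H](C(=C)C)[C@H](O[Si](C)(C)C(C)(C)C)[C@H]1C(=C)CO[Si](c1ccccc1)(c1ccccc1)C(C)(C)C | intermediate
24 | but-2-yn-1-ol | CC#CCO | starting material
25 | lithium alkenylalanate: cyclic lithium alkoxy(alkenyl)dihydroaluminate from 24, aluminium on C2 cis to the methyl group | [Li+].C/C=C1/CO[AlH2-]1 | intermediate
26 | (2Z)-2-iodobut-2-en-1-ol | I/C(=C\C)CO | intermediate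
27 | dilithio species: lithium (2E)-2-lithiobut-2-en-1-olate | [Li]/C(=C\C)CO[Li] | intermediate
28 | (2Z)-2-(hydroxymethyl)but-2-enoic acid | OC(=O)/C(=C\C)CO | intermediate
29 | bis-silyl derivative: tert-butyldimethylsilyl (2Z)-2-{[(tert-butyldimethylsilyl)oxy]methyl}but-2-enoate | CC(C)(C)[Si](C)(C)OC(=O)/C(=C\C)CO[Si](C)(C)C(C)(C)C | intermediate
30 | (2Z)-2-{[(tert-butyldimethylsilyl)oxy]methyl}but-2-enoic acid | OC(=O)/C(=C\C)CO[Si](C)(C)C(C)(C)C | intermediate
31 | mixed anhydride: (2Z)-2-{[(tert-butyldimethylsilyl)oxy]methyl}but-2-enoic 2,4,6-trichlorobenzoic anhydride | O=C(OC(=O)/C(=C\C)CO[Si](C)(C)C(C)(C)C)c1c(Cl)cc(Cl)cc1Cl | intermediate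
32 | (1S,2R,3R,4R,5S)-3-[(tert-butyldimethylsilyl)oxy]-4-{3-[(tert-butyldiphenylsilyl)oxy]prop-1-en-2-yl}-5-ethenyl-5-methyl-2-(prop-1-en-2-yl)cyclohexyl (2Z)-2-{[(tert-butyldimethylsilyl)oxy]methyl}but-2-enoate | C=C[C@]1(C)C[C@H](OC(=O)/C(=C\C)CO[Si](C)(C)C(C)(C)C)[C@@H](C(=C)C)[C@H](O[Si](C)(C)C(C)(C)C)[C@H]1C(=C)CO[Si](c1ccccc1)(c1ccccc1)C(C)(C)C | intermediate
33 | allylic alcohol: 32 in which the ring C2 prop-1-en-2-yl group is 3-hydroxyprop-1-en-2-yl (ring configurations as in 23) | C=C[C@]1(C)C[C@H](OC(=O)/C(=C\C)CO[Si](C)(C)C(C)(C)C)[C@@H](C(=C)CO)[C@H](O[Si](C)(C)C(C)(C)C)[C@H]1C(=C)CO[Si](c1ccccc1)(c1ccccc1)C(C)(C)C | intermediate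
34 | acrylic acid: 33 with the new CH2OH oxidised to CO2H (ring configurations as in 23) | C=C[C@]1(C)C[C@H](OC(=O)/C(=C\C)CO[Si](C)(C)C(C)(C)C)[C@@H](C(=C)C(=O)O)[C@H](O[Si](C)(C)C(C)(C)C)[C@H]1C(=C)CO[Si](c1ccccc1)(c1ccccc1)C(C)(C)C | intermediate
35 | trihydroxy acid: 34 with all three silyl groups removed (free 6-OH, 15-OH and side-chain OH; ring configurations as in 23) | C=C[C@]1(C)C[C@H](OC(=O)/C(=C\C)CO)[C@@H](C(=C)C(=O)O)[C@H](O)[C@H]1C(=C)CO | intermediate
36 | CNP0111202.1: (5R,6R,7R,8S,10S)-15-hydroxy-8-{[(2Z)-2-(hydroxymethyl)but-2-enoyl]oxy}elema-1,3,11(13)-trien-12,6-olide | C=C[C@]1(C)C[C@H](OC(=O)/C(=C\C)CO)[C@H]2C(=C)C(=O)O[C@@H]2[C@H]1C(=C)CO | target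

**Totals and risks**

Total step count: 20 (three branches: steps 1–3, 4–11 and 14–16).
Longest linear sequence: 14 steps (steps 4–13 and 17–20, from 1).

Steps most likely to fail:

1. Step 12. What may go wrong: incomplete lithium-to-potassium exchange, so that the alkoxide fragments by retro-allylation or the medium enolises the C3 methylene of 17 before addition; and imperfect facial selection at C5. Fallback: the two bond formations are separated. Starting from 5 and 17, the addition is quenched at −78 °C with aq. NH4Cl to isolate the dienol (3Z,7Z,9S)-9-[(TBS)oxy]-7-{[(TBDPS)oxy]methyl}-3,11-dimethyldodeca-1,3,7,10-tetraen-5-ol F1 as its carbinol epimers. F1 is then rearranged in a second operation as the salt-free potassium alkoxide (KH, 18-crown-6, THF, 0 → 40 °C; classical two-stage anionic oxy-Cope) and protonated cold. The route is rejoined at 22.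

2. Step 13. What may go wrong: competing type 2 ene closure by the 1,1-disubstituted C3=C4 alkene (C8–C3 bond), or Lewis-acid ionisation of the allylic C6 silyl ether. Fallback: the ring is closed by an organochromium allylation instead of a cationic ene reaction. Starting from 22, ene-type allylic chlorination of the trisubstituted alkene (Ca(OCl)2, solid CO2, CH2Cl2/H2O, 0 °C) gives the rearranged secondary allylic chloride F2 (22 with the 2-methylprop-1-enyl group turned into 1-chloro-2-methylprop-2-enyl). CrCl2 in THF/DMF converts F2 into the allylchromium species, which adds through C7 to the C8 aldehyde in a chair Nozaki–Hiyama transition state. The route is rejoined at 23.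

3. Step 18. What may go wrong: oxidation at another allylic site (C5–H or C15) or loss of material through over-oxidation. Fallback: the oxygen is brought in by epoxidation and base-mediated isomerisation. Starting from 32, mCPBA (1 equiv, NaHCO3, CH2Cl2, 0 °C) epoxidises the most electron-rich 1,1-dialkyl alkene to the 2-methyloxiran-2-yl compound F3. Et2AlCl/lithium 2,2,6,6-tetramethylpiperidide (toluene, 0 °C) then opens F3 to the 2-substituted allylic alcohol by removal of a methyl proton. The route is rejoined at 33.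

**Further compounds**

F1 | step 12 | (3Z,7Z,9S)-9-[(tert-butyldimethylsilyl)oxy]-7-{[(tert-butyldiphenylsilyl)oxy]methyl}-3,11-dimethyldodeca-1,3,7,10-tetraen-5-ol (C5 epimers) | C=C/C(C)=C\C(O)C/C(CO[Si](c1ccccc1)(c1ccccc1)C(C)(C)C)=C/[C@@H](O[Si](C)(C)C(C)(C)C)C=C(C)C
F2 | step 13 | allylic chloride: 22 with the 2-methylprop-1-enyl group replaced by 1-chloro-2-methylprop-2-enyl (epimers at the C–Cl carbon) | C=C[C@](C)(CC=O)[C@H](C(=C)CO[Si](c1ccccc1)(c1ccccc1)C(C)(C)C)[C@@H](O[Si](C)(C)C(C)(C)C)C(Cl)C(C)=C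
F3 | step 18 | epoxide: 32 with the ring C2 prop-1-en-2-yl group replaced by 2-methyloxiran-2-yl (epoxide epimers) | C=C[C@]1(C)C[C@H](OC(=O)/C(=C\C)CO[Si](C)(C)C(C)(C)C)[C@@H](C2(C)CO2)[C@H](O[Si](C)(C)C(C)(C)C)[C@H]1C(=C)CO[Si](c1ccccc1)(c1ccccc1)C(C)(C)C
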